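**Strategy**

The route rests on disconnecting the C4–C5 bond (clerodane numbering), shared by the butenolide and ring A and ending at quaternary C5. The key step exploits two features: the C7 acetoxy oxygen, 1,3 to C5, is carried as a ketone that makes C5 the β-carbon of a ring-B enone, and the lactone oxygen on C19 tethers a phosphonoacetate. The precursor also carries a 3-oxopropyl arm on C10. Base adds the phosphonate carbanion C4 to C5, closing the lactone and setting C5, and an intramolecular Horner–Wadsworth–Emmons reaction closes ring A (C3=C4) in the same operation. One organocatalytic stereocentre (C10) relays the others; a vinylogous Michael spirocyclisation and epoxidation finish.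

Key step: step 9

Remark on numbering: ring A = C1, C2, C3, C4, C5, C10; ring B = C5, C6, C7, C8, C9, C10; ring C = C1, C10, C9, C11, C12, C13. C17 and C20 are the methyls on C8 and C9, C18 is the butenolide carbonyl on C4, C19 the OCH2 on C5, C12 the ketone, C13 the spiro carbon, C14 and C15 the epoxide carbons, C16 the spirolactone carbonyl.

Assumption: the prolinol silyl ether in step 1 follows the usual steric-shielding model, which points to the (R)-catalyst for (S)-4; the catalyst enantiomer is chosen to match.

Assumption: hex-5-enal and 3-bromofuran-2(5H)-one are taken as purchasable; each is otherwise one routine operation from hex-5-en-1-ol or furan-2(5H)-one.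

**Route**

Step 1
Reactants: 1 hex-5-enal; 2 but-3-en-2-one
Product: 4 (S)-4-(but-3-en-1-yl)cyclohex-2-en-1-one, via keto aldehyde 3 (not isolated)
Conditions: (R)-α,α-diphenylprolinol trimethylsilyl ether (10 mol %), ethyl 3,4-dihydroxybenzoate (20 mol %), neat, 4 °C; then LiOH (cat.), i-PrOH, rt
Reagents that add atoms: none
Why: Enamine-catalysed Michael addition of the aldehyde to the vinyl ketone and base-mediated intramolecular aldol condensation (organocatalytic Robinson-type annulation) should give the 4-substituted cyclohexenone; the prolinol ether shields one enamine face and so sets C10, the stereocentre from which all others are relayed.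

Step 2
Reactants: 4 (S)-4-(but-3-en-1-yl)cyclohex-2-en-1-one
Product: 6 (S)-4-(but-3-en-1-yl)-3-methylcyclohex-2-en-1-one, via silyl enol ether 5 (not isolated)
Conditions: MeMgBr, CuBr·SMe2 (10 mol %), TMSCl, HMPA, THF, −78 °C; then Pd(OAc)2, MeCN, rt
Reagents that add atoms: methylmagnesium bromide, C[Mg]Br
Why: Copper-catalysed 1,4-addition trapped as silyl enol ether 5 followed by Saegusa–Ito oxidation should return the enone with the C20 methyl on the β-carbon C9; the C9 centre formed in between is planarised again and C10 is not touched.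

Step 3
Reactants: 6 (S)-4-(but-3-en-1-yl)-3-methylcyclohex-2-en-1-one; 7 (1,3-dioxolan-2-ylmethyl)magnesium bromide
Product: 10 (2S,3R,4S)-4-(but-3-en-1-yl)-3-(1,3-dioxolan-2-ylmethyl)-2,3-dimethylcyclohexan-1-one, via silyl enol ether 8 (not isolated), via lithium enolate 9 (not isolated)
Conditions: CuBr·SMe2 (20 mol %), TMSCl, HMPA, THF, −78 to −40 °C; then MeLi, THF, 0 °C; MeI, −78 to 0 °C; then NaOMe (cat.), MeOH, rt
Reagents that add atoms: iodomethane, CI
Why: Chlorosilane-accelerated copper-catalysed conjugate addition should create quaternary C9 with the new CH2 group (C11) anti to the adjacent C10 side chain (the usual trans selectivity of 4-substituted cyclohexenones), the regiodefined enolate released by MeLi is C-methylated at C8, and methoxide equilibration should leave the C8 methyl equatorial, cis to the C9 methyl.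

Step 4
Reactants: 10 (2S,3R,4S)-4-(but-3-en-1-yl)-3-(1,3-dioxolan-2-ylmethyl)-2,3-dimethylcyclohexan-1-one
Product: 12 (4S,5R,6S)-4-(but-3-en-1-yl)-5-(1,3-dioxolan-2-ylmethyl)-5,6-dimethylcyclohex-2-en-1-one, via selenide 11 (not isolated)
Conditions: LDA, THF, −78 °C; PhSeBr; then 30% H2O2, pyridine, CH2Cl2, 0 °C to rt
Reagents that add atoms: none
Why: Kinetic deprotonation at the unhindered C6 methylene, α-selenenylation and selenoxide syn-elimination should give the C5=C6 enone; no stereocentre is formed and the terminal alkene is left alone by one equivalent of PhSeBr at −78 °C.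

Step 5
Reactants: 12 (4S,5R,6S)-4-(but-3-en-1-yl)-5-(1,3-dioxolan-2-ylmethyl)-5,6-dimethylcyclohex-2-en-1-one; 13 (chloromethyl)(isopropoxy)dimethylsilane
Product: 15 (2S,3R,4S,5R)-4-(but-3-en-1-yl)-3-(1,3-dioxolan-2-ylmethyl)-5-(hydroxymethyl)-2,3-dimethylcyclohexan-1-one, via silane 14 (not isolated)
Conditions: 13, Mg, THF (Grignard reagent); CuI (10 mol %), THF, −78 to −30 °C; aq. NH4Cl; then KF, KHCO3, 30% H2O2, THF/MeOH, rt
Reagents that add atoms: hydrogen peroxide, OO
Why: Copper-catalysed conjugate addition of the silylmethyl Grignard reagent (a hydroxymethyl anion equivalent) to C5 should occur anti to the C10 side chain, and Tamao oxidation of the C–Si bond gives the C19 alcohol; the C5 centre is temporary and is erased in step 7.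

Step 6
Reactants: 15 (2S,3R,4S,5R)-4-(but-3-en-1-yl)-3-(1,3-dioxolan-2-ylmethyl)-5-(hydroxymethyl)-2,3-dimethylcyclohexan-1-one; 16 2-(dimethoxyphosphoryl)acetic acid
Product: 17 [(1R,2S,3R,4S)-2-(but-3-en-1-yl)-3-(1,3-dioxolan-2-ylmethyl)-3,4-dimethyl-5-oxocyclohexyl]methyl 2-(dimethoxyphosphoryl)acetate
Conditions: DCC, DMAP (cat.), CH2Cl2, 0 °C to rt
Reagents that add atoms: none
Why: Steglich esterification of the primary alcohol installs the C18–C4 unit as the tether for the key step; no stereocentre is affected.

Step 7
Reactants: 17 [(1R,2S,3R,4S)-2-(but-3-en-1-yl)-3-(1,3-dioxolan-2-ylmethyl)-3,4-dimethyl-5-oxocyclohexyl]methyl 2-(dimethoxyphosphoryl)acetate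
Product: 18 [(4S,5R,6R)-6-(but-3-en-1-yl)-5-(1,3-dioxolan-2-ylmethyl)-4,5-dimethyl-3-oxocyclohex-1-en-1-yl]methyl 2-(dimethoxyphosphoryl)acetate
Conditions: IBX, 4-methoxypyridine N-oxide, DMSO, rt to 40 °C
Reagents that add atoms: none
Why: IBX-mediated dehydrogenation of the ketone can only run towards C5–C6, because the carbon next to C8 is quaternary, and should give the γ-acyloxy enone with C5 as β-carbon under non-basic conditions that leave the phosphonoacetate alone.

Step 8
Reactants: 18 [(4S,5R,6R)-6-(but-3-en-1-yl)-5-(1,3-dioxolan-2-ylmethyl)-4,5-dimethyl-3-oxocyclohex-1-en-1-yl]methyl 2-(dimethoxyphosphoryl)acetate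
Product: 19 [(4S,5R,6R)-5-(1,3-dioxolan-2-ylmethyl)-4,5-dimethyl-3-oxo-6-(3-oxopropyl)cyclohex-1-en-1-yl]methyl 2-(dimethoxyphosphoryl)acetate
Conditions: O3, CH2Cl2, −78 °C (stopped at first excess of ozone); then PPh3, −78 °C to rt
Reagents that add atoms: ozone, [O-][O+]=O
Why: Ozonolysis with reductive work-up should cleave the electron-rich terminal alkene much faster than the conjugated trisubstituted enone and unveil the C3 aldehyde.

Step 9
Reactants: 19 [(4S,5R,6R)-5-(1,3-dioxolan-2-ylmethyl)-4,5-dimethyl-3-oxo-6-(3-oxopropyl)cyclohex-1-en-1-yl]methyl 2-(dimethoxyphosphoryl)acetate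
Product: 21 tricyclic keto lactone (7-oxo-18,19-olide with C3=C4, rings A and B trans-fused, C12 as dioxolane), via phosphonate lactone 20 (not isolated)
Conditions: LiCl, DBU, MeCN (0.005 M), 0 °C to rt
Reagents that add atoms: none
Why: LiCl and DBU generate the lithium-chelated phosphonoacetate carbanion (C4), which adds to C5, the β-carbon of the ring-B enone, through the C19–O–C18 ester tether (intramolecular Michael addition) and so closes the γ-lactone by forming C4–C5; phosphonate 20 is deprotonated again and attacks the C3 aldehyde in an intramolecular Horner–Wadsworth–Emmons olefination that closes ring A. The closest known reactions are base-mediated cyclisations of γ-(phosphonoacetoxy) enones and enoates to α-phosphono-γ-lactones and HWE ring closures under mild LiCl/amine conditions. The lactone closes 5-exo-trig and ring A by six-membered olefination with loss of dimethyl phosphate, which makes the sequence irreversible. The only new stereocentre, quaternary C5, is set by the substrate: the carbanion should attack the enone face anti to the adjacent C10 side chain and to the axial C9 methyl, as in conjugate additions to 4-substituted cyclohexenones, so that C4 ends trans to C1 and the A/B fusion is trans. The step needs the conjugate addition to precede olefination and to beat bimolecular HWE; a direct HWE would need a nine-membered ring, high dilution disfavours the bimolecular path, and a wrongly configured Michael adduct can revert by retro-Michael reaction. C8, alpha to the C7 ketone, should settle as the equatorial methyl under these conditions.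

Step 10
Reactants: 21 tricyclic keto lactone
Product: 22 axial C7 alcohol (7-hydroxy-18,19-olide, OH syn to C19 and C20)
Conditions: NaBH4, MeOH/THF, −40 °C
Reagents that add atoms: none
Why: Borohydride reduction of the only ketone (lactone, acetal and conjugated ester are inert) should occur from the equatorial side, because the axial trajectory is blocked by the syn-axial C19 methylene and C20 methyl, and so give the axial C7 alcohol.

Step 11
Reactants: 22 axial C7 alcohol
Product: 23 C7 acetate
Conditions: Ac2O, DMAP, pyridine, 40 °C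
Reagents that add atoms: acetic anhydride, CC(=O)OC(C)=O
Why: DMAP-catalysed acetylation of the hindered axial secondary alcohol; no stereocentre changes.

Step 12
Reactants: 23 C7 acetate
Product: 25 dienoate (C1=C2 and C3=C4 conjugated with the C18 lactone carbonyl), via silyl ketene acetal 24 (not isolated)
Conditions: LiHMDS, TBSCl, HMPA, THF, −78 °C; then Pd(OAc)2, MeCN, rt
Reagents that add atoms: none
Why: Deprotonation of the α-alkylidene lactone at its only γ-position (C2), O-silylation and Saegusa–Ito oxidation of the silyl dienol ether (palladation, then β-hydride elimination of H-1, the only one available because C5 is quaternary) should give the dienoate and make C1 an electrophilic δ-carbon.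

Step 13
Reactants: 25 dienoate
Product: 26 C12 aldehyde
Conditions: p-TsOH·H2O (cat.), acetone/H2O, 40 °C
Reagents that add atoms: water, O
Why: Acid-catalysed acetal hydrolysis releases the C12 aldehyde; acetate, lactone and dienoate are stable to dilute acid.

Step 14
Reactants: 26 C12 aldehyde; 27 3-bromofuran-2(5H)-one
Product: 28 C12 carbinol (3-(1-hydroxyalkyl)butenolide, mixture at C12)
Conditions: CrCl2 (4 equiv), NiCl2 (2 mol %), DMF, rt
Reagents that add atoms: none
Why: Nozaki–Hiyama–Kishi coupling: the alkenylchromium species from the α-bromobutenolide should add chemoselectively to the aldehyde in the presence of the esters and the dienoate; the C12 carbinol centre is removed in step 15.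

Step 15
Reactants: 28 C12 carbinol
Product: 29 3-acylbutenolide (C12 ketone)
Conditions: Dess–Martin periodinane, NaHCO3, CH2Cl2, 0 °C
Reagents that add atoms: none
Why: Dess–Martin oxidation of the secondary allylic alcohol gives the 3-acylbutenolide, whose γ-protons (C15) are now acidic.

Step 16
Reactants: 29 3-acylbutenolide
Product: 30 spiro enol lactone (ring C closed, C13 spiro, C14=C15 enol lactone)
Conditions: DBU (0.3 equiv), MeCN (0.005 M), 0 °C to rt
Reagents that add atoms: none
Why: DBU deprotonates C15 to the 3-acylfuran-2-olate (a cyclic β-keto ester enolate), whose α-carbon C13 adds 6-exo-trig to C1 of the dienoate (intramolecular vinylogous 1,6-Michael addition) and reprotonation returns the C3=C4 butenolide; the reversible addition should favour the all-trans, all-chair tricycle (H-1 axial, anti to H-10) and, from the dipole-minimised non-chelated enolate, the C13 epimer with the lactone carbonyl C16 axial.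

Step 17
Reactants: 30 spiro enol lactone
Product: 31 target CNP0308057.1
Conditions: dimethyldioxirane, acetone/CH2Cl2, −20 °C
Reagents that add atoms: dimethyldioxirane, CC1(C)OO1
Why: Dimethyldioxirane should epoxidise only the electron-rich enol-lactone double bond C14=C15 (the conjugated butenolide is inert), from the face flanked by the flat C12 carbonyl and not by the C1 methine and ring A, which sets C14 and C15.

**Compound list**

1 | hex-5-enal | C=CCCCC=O | starting material
2 | but-3-en-2-one | CC(=O)C=C | starting material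
3 | (S)-2-(but-3-en-1-yl)-5-oxohexanal | O=C[C@@H](CCC=C)CCC(C)=O | intermediate (not isolated)
4 | (S)-4-(but-3-en-1-yl)cyclohex-2-en-1-one | O=C1C=C[C@@H](CCC=C)CC1 | intermediate
5 | trimethylsilyl enol ether of trans-4-(but-3-enyl)-3-methylcyclohexanone | C[Si](C)(C)OC1=C[C@H](C)[C@@H](CCC=C)CC1 | intermediate (not isolated)
6 | (S)-4-(but-3-en-1-yl)-3-methylcyclohex-2-en-1-one | O=C1C=C(C)[C@@H](CCC=C)CC1 | intermediate
7 | (1,3-dioxolan-2-ylmethyl)magnesium bromide | Br[Mg]CC1OCCO1 | starting material
8 | trimethylsilyl enol ether of the C9 conjugate adduct (C11 trans to the C10 chain) | C[Si](C)(C)OC1=C[C@](C)(CC2OCCO2)[C@@H](CCC=C)CC1 | intermediate (not isolated)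
9 | lithium enolate of the C9 conjugate adduct | [Li]OC1=C[C@](C)(CC2OCCO2)[C@@H](CCC=C)CC1 | intermediate (not isolated)
10 | (2S,3R,4S)-4-(but-3-en-1-yl)-3-(1,3-dioxolan-2-ylmethyl)-2,3-dimethylcyclohexan-1-one | O=C1[C@@H](C)[C@](C)(CC2OCCO2)[C@@H](CCC=C)CC1 | intermediate
11 | 6-(phenylselanyl) derivative of 10 (mixture at C6) | O=C1[C@@H](C)[C@](C)(CC2OCCO2)[C@@H](CCC=C)CC1[Se]c1ccccc1 | intermediate (not isolated)
12 | (4S,5R,6S)-4-(but-3-en-1-yl)-5-(1,3-dioxolan-2-ylmethyl)-5,6-dimethylcyclohex-2-en-1-one | O=C1[C@@H](C)[C@](C)(CC2OCCO2)[C@@H](CCC=C)C=C1 | intermediate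
13 | (chloromethyl)(isopropoxy)dimethylsilane | CC(C)O[Si](C)(C)CCl | starting material
14 | (2S,3R,4S,5R)-4-(but-3-en-1-yl)-3-(1,3-dioxolan-2-ylmethyl)-5-{[isopropoxy(dimethyl)silyl]methyl}-2,3-dimethylcyclohexan-1-one | O=C1[C@@H](C)[C@](C)(CC2OCCO2)[C@@H](CCC=C)[C@H](C[Si](C)(C)OC(C)C)C1 | intermediate (not isolated)
15 | (2S,3R,4S,5R)-4-(but-3-en-1-yl)-3-(1,3-dioxolan-2-ylmethyl)-5-(hydroxymethyl)-2,3-dimethylcyclohexan-1-one | O=C1[C@@H](C)[C@](C)(CC2OCCO2)[C@@H](CCC=C)[C@H](CO)C1 | intermediate
16 | 2-(dimethoxyphosphoryl)acetic acid | COP(=O)(OC)CC(=O)O | starting material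
17 | [(1R,2S,3R,4S)-2-(but-3-en-1-yl)-3-(1,3-dioxolan-2-ylmethyl)-3,4-dimethyl-5-oxocyclohexyl]methyl 2-(dimethoxyphosphoryl)acetate | O=C1[C@@H](C)[C@](C)(CC2OCCO2)[C@@H](CCC=C)[C@H](COC(=O)CP(=O)(OC)OC)C1 | intermediate
18 | [(4S,5R,6R)-6-(but-3-en-1-yl)-5-(1,3-dioxolan-2-ylmethyl)-4,5-dimethyl-3-oxocyclohex-1-en-1-yl]methyl 2-(dimethoxyphosphoryl)acetate | O=C1C=C(COC(=O)CP(=O)(OC)OC)[C@H](CCC=C)[C@@](C)(CC2OCCO2)[C@@H]1C | intermediate
19 | [(4S,5R,6R)-5-(1,3-dioxolan-2-ylmethyl)-4,5-dimethyl-3-oxo-6-(3-oxopropyl)cyclohex-1-en-1-yl]methyl 2-(dimethoxyphosphoryl)acetate | O=C1C=C(COC(=O)CP(=O)(OC)OC)[C@H](CCC=O)[C@@](C)(CC2OCCO2)[C@@H]1C | intermediate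
20 | spiro α-(dimethoxyphosphoryl)-γ-lactone ketone (C4–C5 formed, C4 trans to the C10 chain, mixture at C4) | O=C1C[C@]2(COC(=O)C2P(=O)(OC)OC)[C@H](CCC=O)[C@@](C)(CC2OCCO2)[C@@H]1C | intermediate (not isolated)
21 | tricyclic keto lactone: 7-oxo-18,19-olide, C3=C4, trans A/B fusion (C19 syn to C20, H-10 anti), C12 as dioxolane | O=C1C[C@@]23COC(=O)C2=CCC[C@@H]3[C@@](C)(CC2OCCO2)[C@@H]1C | intermediate
22 | axial C7 alcohol of 21 (OH syn to C19 and C20) | O[C@@H]1C[C@@]23COC(=O)C2=CCC[C@@H]3[C@@](C)(CC2OCCO2)[C@@H]1C | intermediate
23 | C7 acetate of 22 | CC(=O)O[C@@H]1C[C@@]23COC(=O)C2=CCC[C@@H]3[C@@](C)(CC2OCCO2)[C@@H]1C | intermediate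
24 | tert-butyldimethylsilyl ketene acetal of 23 (C18=C4 and C2=C3) | CC(=O)O[C@@H]1C[C@@]23COC(O[Si](C)(C)C(C)(C)C)=C2C=CC[C@@H]3[C@@](C)(CC2OCCO2)[C@@H]1C | intermediate (not isolated)
25 | dienoate: C1=C2 and C3=C4 conjugated with the 18,19-olide, C7 acetate, C12 as dioxolane | CC(=O)O[C@@H]1C[C@@]23COC(=O)C2=CC=C[C@@H]3[C@@](C)(CC2OCCO2)[C@@H]1C | intermediate
26 | C12 aldehyde of the dienoate | CC(=O)O[C@@H]1C[C@@]23COC(=O)C2=CC=C[C@@H]3[C@@](C)(CC=O)[C@@H]1C | intermediate
27 | 3-bromofuran-2(5H)-one | O=C1OCC=C1Br | starting material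
28 | C12 carbinol: 3-(1-hydroxyalkyl)furan-2(5H)-one (mixture at C12) | CC(=O)O[C@@H]1C[C@@]23COC(=O)C2=CC=C[C@@H]3[C@@](C)(CC(O)C2=CCOC2=O)[C@@H]1C | intermediate
29 | 3-acylbutenolide (C12 ketone) | CC(=O)O[C@@H]1C[C@@]23COC(=O)C2=CC=C[C@@H]3[C@@](C)(CC(=O)C2=CCOC2=O)[C@@H]1C | intermediate
30 | spiro enol lactone: ring C closed, all-trans ring fusions, C16 carbonyl axial on C13, C14=C15 | CC(=O)O[C@@H]1C[C@@]23COC(=O)C2=CC[C@@H]2[C@@H]3[C@@](C)(CC(=O)[C@]23C(=O)OC=C3)[C@@H]1C | intermediate
31 | CNP0308057.1 | CC(=O)O[C@@H]1C[C@@]23COC(=O)C2=CC[C@@H]2[C@@H]3[C@@](C)(CC(=O)[C@]23C(=O)O[C@H]2O[C@H]23)[C@@H]1C | target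

**Count and risks**

Total step count: 17. Longest linear sequence: 17 steps (the route is linear).

Steps most likely to fail:

1. Step 16. The furanolate may add to the acylbutenolide of a second molecule (oligomerisation) instead of closing ring C, or may cyclise through the metal-bridged enolate conformer and give the C13 epimer. Fallback, from 29 back to 30: the nucleophile is made neutral and isolable. Silylation (TIPSOTf, Et3N, CH2Cl2, 0 °C) gives the 3-acyl-2-(triisopropylsilyloxy)furan F1. A Lewis-acid-catalysed intramolecular vinylogous Mukaiyama–Michael addition to the dienoate (Sc(OTf)3 cat., CH2Cl2, −78 °C, then aqueous work-up) then closes ring C to 30 without a free enolate and through an open, non-chelated transition state.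

2. Step 9. The cascade may lose its order (olefination between two molecules before the lactone closes), or the conjugate addition may show poor facial selectivity, helped by epimerisation at C10 through γ-deprotonation of the enone. Fallback, from 18 back to 21: the two events are separated and ring A is closed by metathesis instead of olefination. The Michael addition is run alone under equilibrating conditions (Cs2CO3, MeCN) to give the spirolactone phosphonate F2, with the butenyl chain still in place. HWE methylenation with paraformaldehyde (K2CO3, THF) gives the α-methylene lactone F3. Ring-closing metathesis with the butenyl chain (second-generation Grubbs catalyst, CH2Cl2, 40 °C) then gives 21.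

3. Step 12. Deprotonation may be unselective between the γ-position of the unsaturated lactone and the acetate, or the palladium-mediated oxidation of the dienol ether may be incomplete. Fallback, from 23 back to 25: the diene is made by oxidation and elimination instead of enolate chemistry. Allylic oxidation at C2 (SeO2, t-BuOOH, CH2Cl2) gives the C2 allylic alcohol F4. Mesylation (MsCl, Et3N) gives the mesylate F5. 1,2-Elimination with DBU (loss of H-1) gives 25.

**Further compounds**

F1 | step 16 | 3-acyl-2-(triisopropylsilyloxy)furan derived from 29 | CC(=O)O[C@@H]1C[C@@]23COC(=O)C2=CC=C[C@@H]3[C@@](C)(CC(=O)c2ccoc2O[Si](C(C)C)(C(C)C)C(C)C)[C@@H]1C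
F2 | step 9 | spirolactone phosphonate with intact but-3-enyl chain (mixture at C4) | O=C1C[C@]2(COC(=O)C2P(=O)(OC)OC)[C@H](CCC=C)[C@@](C)(CC2OCCO2)[C@@H]1C
F3 | step 9 | α-methylene spirolactone with but-3-enyl chain | O=C1C[C@]2(COC(=O)C2=C)[C@H](CCC=C)[C@@](C)(CC2OCCO2)[C@@H]1C
F4 | step 12 | C2 allylic alcohol of 23 (mixture at C2) | CC(=O)O[C@@H]1C[C@@]23COC(=O)C2=CC(O)C[C@@H]3[C@@](C)(CC2OCCO2)[C@@H]1C
F5 | step 12 | C2 mesylate of F4 | CC(=O)O[C@@H]1C[C@@]23COC(=O)C2=CC(OS(C)(=O)=O)C[C@@H]3[C@@](C)(CC2OCCO2)[C@@H]1C
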